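Ring A bears its three substituents mutually meta: OH at C1, the dodecamethylene chain at C3 and the diaryl ether oxygen at C5. That pattern is the imprint of a 4-oxygenated 6-alkyl-2-pyrone (supplying C6, C1, C2, C3) joined to an oxygen-substituted alkyne (supplying C4, C5), so ring A is disconnected at C3–C4 and C5–C6. In the key step a 4-tosyloxy-2-pyrone, tethered through twelve methylenes to the para position of a 2,6-dimethoxyphenyl ethynyl ether (ring B), undergoes intramolecular [4+2] cycloaddition and loses CO2, creating ring A, the diaryl ether and the 20-membered ring in one operation. Two deprotections then give the target.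

Key step: step 7

Remark: the target has no stereocentre; 11-chloroundec-1-ene is taken as the commercial C11 unit because a primary chloride is inert to phenoxide, n-BuLi and palladium until it is exchanged for iodide.

Step 1
Reactants: 1 4-bromo-2,6-dimethoxyphenol; 2 11-chloroundec-1-ene
Product: 4 4-(11-chloroundecyl)-2,6-dimethoxyphenol, via B-(11-chloroundecyl)-9-BBN 3 (not isolated)
Conditions: 2, 9-BBN, THF, 0 °C → rt; then 1, Pd(OAc)2 (cat.), SPhos, K3PO4, THF/H2O, 65 °C
Reagents that add atoms: none
Why: Anti-Markovnikov hydroboration followed by B-alkyl Suzuki–Miyaura coupling, in which zerovalent palladium inserts into the aryl C–Br bond far faster than into the primary C–Cl bond and the hindered phenoxide does not displace a primary chloride in aqueous THF.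

Step 2
Reactants: 4 4-(11-chloroundecyl)-2,6-dimethoxyphenol; 5 trichloroethylene
Product: 7 5-(11-chloroundecyl)-2-{[(E)-1,2-dichloroethenyl]oxy}-1,3-dimethoxybenzene, via dichloroacetylene 6 (not isolated)
Conditions: K2CO3, DMF, 70 °C, argon (excess 5)
Reagents that add atoms: none
Why: Base-mediated dehydrochlorination of 5 gives the haloalkyne in dilute solution, and anti addition of the phenoxide across it (nucleophilic addition to a haloalkyne) should give the (E)-dichlorovinyl ether faster than the phenoxide attacks the primary chloride.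

Step 3
Reactants: 7 5-(11-chloroundecyl)-2-{[(E)-1,2-dichloroethenyl]oxy}-1,3-dimethoxybenzene
Product: 10 {[4-(11-chloroundecyl)-2,6-dimethoxyphenoxy]ethynyl}trimethylsilane, via aryl chloroethynyl ether 8 (not isolated), via lithium aryloxyacetylide 9 (not isolated)
Conditions: n-BuLi (2.3 equiv), THF, −78 → −40 °C; then Me3SiCl, −78 °C → rt
Reagents that add atoms: chlorotrimethylsilane C[Si](C)(C)Cl
Why: Greene-type ynol ether synthesis (vinyl deprotonation, β-elimination of LiCl, Cl/Li exchange, then C-silylation of the acetylide), with the primary alkyl chloride inert to n-BuLi at these temperatures.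

Step 4
Reactants: 10 {[4-(11-chloroundecyl)-2,6-dimethoxyphenoxy]ethynyl}trimethylsilane
Product: 11 {[4-(11-iodoundecyl)-2,6-dimethoxyphenoxy]ethynyl}trimethylsilane
Conditions: NaI, NaHCO3, 2-butanone, 80 °C
Reagents that add atoms: sodium iodide [Na+].[I-]
Why: Finkelstein halide exchange driven by precipitation of NaCl under neutral buffered conditions that a silyl-capped aryl ynol ether (no retro-ene pathway) should tolerate.

Step 5
Reactants: 11 {[4-(11-iodoundecyl)-2,6-dimethoxyphenoxy]ethynyl}trimethylsilane; 12 4-hydroxy-6-methyl-2H-pyran-2-one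
Product: 15 6-[12-(3,5-dimethoxy-4-{[(trimethylsilyl)ethynyl]oxy}phenyl)dodecyl]-2-oxo-2H-pyran-4-yl 4-methylbenzenesulfonate, via dilithio pyrone dianion 13 (not isolated), via lithium pyronate 14 (not isolated)
Conditions: 12 (excess), LiN(i-Pr)2 (2 equiv per 12), THF/DMPU, −78 → −40 °C; 11, −78 → 0 °C; then TsCl, DMAP (cat.), 0 °C → rt
Reagents that add atoms: 4-methylbenzenesulfonyl chloride Cc1ccc(cc1)S(Cl)(=O)=O
Why: Dianion alkylation at the last-deprotonated methyl carbon (as with acetoacetate dianions) followed by O-sulfonylation of the resulting pyronate in the same flask, so that the free vinylogous acid (pKa about 5), which could add to the ynol ether, is never liberated.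

Step 6
Reactants: 15 6-[12-(3,5-dimethoxy-4-{[(trimethylsilyl)ethynyl]oxy}phenyl)dodecyl]-2-oxo-2H-pyran-4-yl 4-methylbenzenesulfonate
Product: 16 6-[12-(4-ethynyloxy-3,5-dimethoxyphenyl)dodecyl]-2-oxo-2H-pyran-4-yl 4-methylbenzenesulfonate
Conditions: n-Bu4NF, AcOH (1:1), THF, −20 °C; quick filtration through Et3N-deactivated silica; used at once
Reagents that add atoms: none
Why: Fluoride-induced protodesilylation of an alkynylsilane, where the C(sp)–Si bond should be cleaved far faster than buffered fluoride attacks the sulfonate or the lactone at low temperature.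

Step 7
Reactants: 16 6-[12-(4-ethynyloxy-3,5-dimethoxyphenyl)dodecyl]-2-oxo-2H-pyran-4-yl 4-methylbenzenesulfonate
Product: 18 macrocyclic diaryl ether with ring A as its 1-tosylate and ring B as its 2',6'-dimethyl ether, via bridged bicyclic lactone 17 (not isolated)
Conditions: syringe-pump addition to o-dichlorobenzene at 160 °C (final concentration about 1 mM), BHT (cat.), argon
Reagents that add atoms: none
Why: Proposed new method: the nucleophilic CH terminus of the ethynyl ether bonds to the electrophilic pyrone C6 and the oxygen-bearing alkyne carbon to pyrone C3 in an asynchronous inverse-electron-demand [4+2] cycloaddition, and the 2-oxabicyclo[2.2.2]octadienone 17 then expels CO2 irreversibly by retro-[4+2] to leave the benzene. The closest known reaction type is the intermolecular Diels–Alder/decarboxylation of 2-pyrones with alkoxyalkynes, ynamines and ketene acetals to give benzenes; new here are the aryl ethynyl ether as dienophile, which turns the alkyne oxygen into a diaryl ether, and the closure of a large ring in the same event. Ring A is closed by the cycloaddition itself (its bonds C3–C4 and C5–C6) and aromatised by the loss of CO2; the 20-membered ring is closed by the same two bonds because the tether runs from pyrone C6 to the ring B carbon para to the ynol oxygen, and slow addition at high dilution should favour this over oligomerisation. No stereocentre results, since the two bridgeheads of 17 become aromatic carbons. The step needs the orientation alkyne CH to C6 (meta pattern, 20-membered ring) and not alkyne CH to C3 (ortho pattern, 19-membered ring); the long tether gives no geometric bias, so this rests on matched polarisation: the ether oxygen makes the CH terminus nucleophilic, the ring oxygen and carbonyl make C6 electrophilic, and the 4-sulfonate lowers the diene LUMO. The aryl group offers no β-hydrogen for the retro-ene fragmentation to a ketene that destroys alkyl ynol ethers on heating.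

Step 8
Reactants: 18 macrocyclic diaryl ether with ring A as its 1-tosylate and ring B as its 2',6'-dimethyl ether
Product: 19 macrocyclic diaryl ether with free ring A phenol and ring B as its 2',6'-dimethyl ether
Conditions: KOH, MeOH/THF, 65 °C; then 1 M HCl
Reagents that add atoms: none
Why: Saponification of an aryl sulfonate by attack of hydroxide or methoxide at sulfur, under which the diaryl ether and the methyl ethers are inert.

Step 9
Reactants: 19 macrocyclic diaryl ether with free ring A phenol and ring B as its 2',6'-dimethyl ether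
Product: 20 CNP0314249.0
Conditions: BBr3, CH2Cl2, −78 °C → rt; then H2O
Reagents that add atoms: none
Why: Lewis-acid cleavage of aryl methyl ethers (boron coordinates oxygen, bromide attacks methyl), while the diaryl ether has no sp3 carbon for bromide to attack and should survive.

Compound list
1 | 4-bromo-2,6-dimethoxyphenol | COc1cc(Br)cc(OC)c1O | starting material
2 | 11-chloroundec-1-ene | C=CCCCCCCCCCCl | starting material
3 | 9-(11-chloroundecyl)-9-borabicyclo[3.3.1]nonane (not isolated) | ClCCCCCCCCCCCB1C2CCCC1CCC2 | intermediate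
4 | 4-(11-chloroundecyl)-2,6-dimethoxyphenol | COc1cc(CCCCCCCCCCCCl)cc(OC)c1O | intermediate
5 | trichloroethylene | ClC=C(Cl)Cl | starting material
6 | dichloroacetylene (not isolated) | ClC#CCl | intermediate
7 | 5-(11-chloroundecyl)-2-{[(E)-1,2-dichloroethenyl]oxy}-1,3-dimethoxybenzene | COc1cc(CCCCCCCCCCCCl)cc(OC)c1O/C(Cl)=C\Cl | intermediate
8 | 2-[(chloroethynyl)oxy]-5-(11-chloroundecyl)-1,3-dimethoxybenzene (not isolated) | COc1cc(CCCCCCCCCCCCl)cc(OC)c1OC#CCl | intermediate
9 | lithium [4-(11-chloroundecyl)-2,6-dimethoxyphenoxy]acetylide (not isolated) | [Li]C#COc1c(OC)cc(CCCCCCCCCCCCl)cc1OC | intermediate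
10 | {[4-(11-chloroundecyl)-2,6-dimethoxyphenoxy]ethynyl}trimethylsilane | COc1cc(CCCCCCCCCCCCl)cc(OC)c1OC#C[Si](C)(C)C | intermediate
11 | {[4-(11-iodoundecyl)-2,6-dimethoxyphenoxy]ethynyl}trimethylsilane | COc1cc(CCCCCCCCCCCI)cc(OC)c1OC#C[Si](C)(C)C | intermediate
12 | 4-hydroxy-6-methyl-2H-pyran-2-one (triacetic acid lactone) | Cc1cc(O)cc(=O)o1 | starting material
13 | dilithium salt of the dianion of 12, deprotonated at OH and at the methyl group (not isolated) | [Li+].[Li+].[CH2-]c1cc([O-])cc(=O)o1 | intermediate
14 | lithium 6-[12-(3,5-dimethoxy-4-{[(trimethylsilyl)ethynyl]oxy}phenyl)dodecyl]-2-oxo-2H-pyran-4-olate (not isolated) | [Li+].[O-]c1cc(=O)oc(CCCCCCCCCCCCc2cc(OC)c(OC#C[Si](C)(C)C)c(OC)c2)c1 | intermediate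
15 | 6-[12-(3,5-dimethoxy-4-{[(trimethylsilyl)ethynyl]oxy}phenyl)dodecyl]-2-oxo-2H-pyran-4-yl 4-methylbenzenesulfonate | Cc1ccc(cc1)S(=O)(=O)Oc1cc(=O)oc(CCCCCCCCCCCCc2cc(OC)c(OC#C[Si](C)(C)C)c(OC)c2)c1 | intermediate
16 | 6-[12-(4-ethynyloxy-3,5-dimethoxyphenyl)dodecyl]-2-oxo-2H-pyran-4-yl 4-methylbenzenesulfonate (key-step precursor) | Cc1ccc(cc1)S(=O)(=O)Oc1cc(=O)oc(CCCCCCCCCCCCc2cc(OC)c(OC#C)c(OC)c2)c1 | intermediate
17 | bridged 2-oxabicyclo[2.2.2]octa-5,7-dien-3-one cycloadduct spanning the macrocycle; racemic, the two bridgeheads can have only one relative configuration (not isolated) | O=C1OC23CCCCCCCCCCCCc4cc(OC)c(c(OC)c4)OC(=C2)C1C(OS(=O)(=O)c1ccc(C)cc1)=C3 | intermediate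
18 | 20-membered diaryl ether macrocycle: ring A 1-tosyloxy, ring A C3 joined by (CH2)12 to ring B C4', ring A C5 joined through O to ring B C1', OMe at C2' and C6' | Cc1ccc(cc1)S(=O)(=O)Oc1cc2cc(c1)Oc1c(OC)cc(cc1OC)CCCCCCCCCCCC2 | intermediate
19 | the same macrocycle with free OH at ring A C1 and OMe at C2' and C6' | Oc1cc2cc(c1)Oc1c(OC)cc(cc1OC)CCCCCCCCCCCC2 | intermediate
20 | CNP0314249.0: the same macrocycle with OH at ring A C1 and at ring B C2' and C6' | Oc1cc2cc(c1)Oc1c(O)cc(cc1O)CCCCCCCCCCCC2 | target

Total step count: 9. Longest linear sequence: 9 steps (from 1; compounds 2, 5 and 12 enter as purchased).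

Steps most likely to fail

1. Step 7. The cycloaddition may be too slow at temperatures the ethynyl ether tolerates, so that oligomerisation or decomposition of the alkyne, or bonding in the reverse orientation, consumes the precursor. The fallback uses known chemistry (Ullmann ether coupling, ring-closing olefin metathesis, hydrogenation); it sets out from 1 and comes back at 19. Suzuki–Miyaura coupling of 1 with allylboronic acid pinacol ester (Pd(dppf)Cl2, K3PO4, THF/H2O, 65 °C) should give 4-allyl-2,6-dimethoxyphenol F1. Separately, single Br/Mg exchange on 1-(benzyloxy)-3,5-dibromobenzene (i-PrMgCl·LiCl, THF, −15 °C) should give [3-(benzyloxy)-5-bromophenyl]magnesium chloride F2, which is alkylated in the same flask with 11-bromoundec-1-ene (Li2CuCl4 cat., THF/NMP) to 1-(benzyloxy)-3-bromo-5-(undec-10-en-1-yl)benzene F3. Ullmann coupling of F1 with F3 (CuI, picolinic acid, K3PO4, DMSO, 90 °C) should give the diaryl ether diene F4. Ring-closing metathesis (second-generation Grubbs catalyst, CH2Cl2, 40 °C, 1 mM) should close the 20-membered cycloalkene F5 as a mixture of E and Z isomers. Hydrogenation (H2, palladium on carbon, EtOAc/EtOH) saturates the alkene and removes the benzyl group to give 19, which continues with step 9.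

2. Step 5. Capture of the delocalised dianion by an unactivated primary iodide may be sluggish, with proton transfer and elimination competing, and O-sulfonylation in the same flask may be incomplete. The fallback replaces the dianion by an O-protected monoanion; it sets out from 12 and 11 and comes back at 15. Mitsunobu O-allylation of 12 (allyl alcohol, PPh3, DIAD, THF) should give 4-(allyloxy)-6-methyl-2H-pyran-2-one F6. Deprotonation at the methyl group (LiN(SiMe3)2, THF/DMPU, −78 °C) gives [4-(allyloxy)-2-oxo-2H-pyran-6-yl]methyllithium F7, which is alkylated with 11 to the 4-allyloxy pyrone F8 carrying the full chain. Pd(PPh3)4 (cat.) and morpholine in THF transfer the allyl group to nitrogen and leave the morpholinium pyronate F9, which is sulfonylated in the same flask (TsCl, Et3N) to give 15 without the free acid being isolated.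

3. Step 6. Fluoride may attack the vinylogous sulfonate or the lactone, and the liberated terminal ethynyl ether may be lost by hydration or oligomerisation during isolation. The fallback removes the silyl group while the pyrone is protected as its anion; it sets out from 11 (through 14, made as in step 5) and comes back at 16. Instead of TsCl, MeOH and K2CO3 are added to 14 at 0 °C, so that methoxide cleaves the C–Si bond and gives potassium 6-[12-(4-ethynyloxy-3,5-dimethoxyphenyl)dodecyl]-2-oxo-2H-pyran-4-olate F10. After removal of the volatiles the salt is sulfonylated (TsCl, Et3N, DMAP, CH2Cl2/MeCN, 0 °C) to give 16 directly.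

Further compounds
F1 | step 7 | 4-allyl-2,6-dimethoxyphenol | C=CCc1cc(OC)c(O)c(OC)c1
F2 | step 7 | [3-(benzyloxy)-5-bromophenyl]magnesium chloride | Cl[Mg]c1cc(Br)cc(OCc2ccccc2)c1
F3 | step 7 | 1-(benzyloxy)-3-bromo-5-(undec-10-en-1-yl)benzene | C=CCCCCCCCCCc1cc(Br)cc(OCc2ccccc2)c1
F4 | step 7 | 5-allyl-2-[3-(benzyloxy)-5-(undec-10-en-1-yl)phenoxy]-1,3-dimethoxybenzene | C=CCc1cc(OC)c(Oc2cc(OCc3ccccc3)cc(CCCCCCCCCC=C)c2)c(OC)c1
F5 | step 7 | 20-membered macrocyclic alkene, ring A 1-benzyloxy, ring B 2',6'-dimethoxy, mixture of E and Z isomers | COc1cc2cc(OC)c1Oc1cc(OCc3ccccc3)cc(c1)CCCCCCCCCC=CC2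
F6 | step 5 | 4-(allyloxy)-6-methyl-2H-pyran-2-one | C=CCOc1cc(=O)oc(C)c1
F7 | step 5 | [4-(allyloxy)-2-oxo-2H-pyran-6-yl]methyllithium | [Li]Cc1cc(OCC=C)cc(=O)o1
F8 | step 5 | 4-(allyloxy)-6-[12-(3,5-dimethoxy-4-{[(trimethylsilyl)ethynyl]oxy}phenyl)dodecyl]-2H-pyran-2-one | C=CCOc1cc(=O)oc(CCCCCCCCCCCCc2cc(OC)c(OC#C[Si](C)(C)C)c(OC)c2)c1
F9 | step 5 | morpholinium 6-[12-(3,5-dimethoxy-4-{[(trimethylsilyl)ethynyl]oxy}phenyl)dodecyl]-2-oxo-2H-pyran-4-olate | C1COCC[NH2+]1.[O-]c1cc(=O)oc(CCCCCCCCCCCCc2cc(OC)c(OC#C[Si](C)(C)C)c(OC)c2)c1
F10 | step 6 | potassium 6-[12-(4-ethynyloxy-3,5-dimethoxyphenyl)dodecyl]-2-oxo-2H-pyran-4-olate | [K+].[O-]c1cc(=O)oc(CCCCCCCCCCCCc2cc(OC)c(OC#C)c(OC)c2)c1
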